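**Plan**

- Retrosynthesis: both O-benzyl groups are cut first, the C8/C9 trans-diol is traced to an 8α,9α-epoxide and then to the C8=C9 alkene, and that ring bond is cut by ring-closing metathesis. The C6–C7 bond (methallyl addition), the C1–C10 bond ([3,3] shift) and the C1–C5 bond (aldol) are then cut back to (S)-terpinen-4-ol.
- Enabling feature: C8 (tertiary, methyl-bearing) and C9 are neighbours in the seven-membered ring and carry trans oxygens. This is the retron of a trisubstituted 8,9-alkene, which metathesis can form from an allyl arm on C1 and a methallyl arm on C6.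
- Forward: ring A (cyclopentane) arises first by ozonolysis/aldol ring contraction of the terpinene ring, the two alkene arms are attached, and ring B (cycloheptene) then closes at C8=C9; oxidation and deprotection finish.
- Stereochemistry: C4 comes from the chiral pool; C1 by chirality transfer from a reagent-set C6 carbinol in an anionic oxy-Cope shift; C5 by equilibration; C6 by chelation-controlled Grignard addition; C8 and C9 by α-face epoxidation and inverting hydrolysis at C8.

Key step: step 8

Remark: (S)-(+)-terpinen-4-ol is assumed to be available in high enantiomeric purity; atoms are numbered as in daucane (C1 methyl-bearing ring-fusion carbon, C4 isopropyl carbinol, C5 ring-fusion CH, C6 ester carbon), and β means the face of the C1 methyl group.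

Step 1
Reactants: 1 (S)-terpinen-4-ol
Product: 2 (4S)-4-(benzyloxy)-1-methyl-4-(propan-2-yl)cyclohex-1-ene
Conditions: KH, THF, 0 °C; BnBr, Bu4NI (cat.), 0 to 60 °C
Reagents that add atoms: benzyl bromide, BrCc1ccccc1
Why: Williamson etherification of the potassium tertiary alkoxide with the reactive benzylic halide should cap the C4 oxygen without touching the stereocentre, benzyl being chosen because it can chelate magnesium in step 6 and falls in the final hydrogenolysis.

Step 2
Reactants: 2 (4S)-4-(benzyloxy)-1-methyl-4-(propan-2-yl)cyclohex-1-ene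
Product: 4 (3S)-3-(benzyloxy)-6-oxo-3-(propan-2-yl)heptanal, via ozonide 3 (not isolated)
Conditions: O3, CH2Cl2, −78 °C (Sudan Red 7B end point); Me2S, −78 °C to rt
Reagents that add atoms: ozone, [O-][O+]=O
Why: Ozonolysis (Criegee mechanism) of the only alkene followed by reductive cleavage of the ozonide should give the keto aldehyde, the benzyl ether surviving when ozone is stopped at the indicator end point and the quaternary C4 not being involved.

Step 3
Reactants: 4 (3S)-3-(benzyloxy)-6-oxo-3-(propan-2-yl)heptanal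
Product: 5 (5R)-5-(benzyloxy)-2-methyl-5-(propan-2-yl)cyclopent-1-ene-1-carbaldehyde
Conditions: piperidine (0.2 equiv), AcOH (0.2 equiv), toluene, 80 °C
Reagents that add atoms: none
Why: Intramolecular aldol condensation through the piperidine enamine of the aldehyde, which attacks the methyl ketone in a five-membered ring closure and dehydrates to the tetrasubstituted enal, should form ring A with C4 untouched, and the product has no α-hydrogen from which benzyl alcohol could be eliminated.

Step 4
Reactants: 5 (5R)-5-(benzyloxy)-2-methyl-5-(propan-2-yl)cyclopent-1-ene-1-carbaldehyde; 6 (−)-B-allyldiisopinocampheylborane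
Product: 7 (1S)-1-[(5R)-5-(benzyloxy)-2-methyl-5-(propan-2-yl)cyclopent-1-en-1-yl]but-3-en-1-ol
Conditions: 6 (1 M in pentane), Et2O, −78 °C; NaOH, H2O2, 0 °C to rt
Reagents that add atoms: none
Why: Brown asymmetric allylboration, in which the borane derived from (+)-α-pinene transfers allyl through a closed six-membered chair transition state to the Si face of the formyl group, should set the C6 carbinol as S under reagent control and not substrate control.

Step 5
Reactants: 7 (1S)-1-[(5R)-5-(benzyloxy)-2-methyl-5-(propan-2-yl)cyclopent-1-en-1-yl]but-3-en-1-ol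
Product: 9 (1R,2R,5R)-5-(benzyloxy)-2-methyl-5-(propan-2-yl)-2-(prop-2-en-1-yl)cyclopentane-1-carbaldehyde, via potassium enolate 8 (not isolated)
Conditions: KH, 18-crown-6, THF, 0 °C to rt; MeOH, 0 °C; AcOH
Reagents that add atoms: none
Why: Anionic oxy-Cope rearrangement, in whose chair transition state the alkoxide should sit pseudo-equatorial because the inside position clashes with the cis methyl on C1 (1,3-allylic strain), so that the S carbinol hands its allyl group to the C1 face anti to the benzyloxy group (1,3-chirality transfer), after which methoxide formed on quenching should equilibrate C5 to the aldehyde with the formyl group trans to the isopropyl group.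

Step 6
Reactants: 9 (1R,2R,5R)-5-(benzyloxy)-2-methyl-5-(propan-2-yl)-2-(prop-2-en-1-yl)cyclopentane-1-carbaldehyde; 10 2-methylallylmagnesium chloride
Product: 11 (1S)-1-[(1S,2R,5R)-5-(benzyloxy)-2-methyl-5-(propan-2-yl)-2-(prop-2-en-1-yl)cyclopentyl]-3-methylbut-3-en-1-ol
Conditions: MgBr2·OEt2, CH2Cl2, −78 °C; 10 (0.5 M in THF), −78 °C; aq NH4Cl
Reagents that add atoms: none
Why: Chelation-controlled Grignard addition (Cram chelate model), in which magnesium bridges the formyl oxygen and the cis β-benzyloxy oxygen in a six-membered ring and the methallyl group should enter from the chelate face flanked by H5, away from the quaternary C1 with its cis methyl group, setting C6 as S.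

Step 7
Reactants: 11 (1S)-1-[(1S,2R,5R)-5-(benzyloxy)-2-methyl-5-(propan-2-yl)-2-(prop-2-en-1-yl)cyclopentyl]-3-methylbut-3-en-1-ol; 12 4-(benzyloxy)benzoic acid
Product: 13 (1S)-1-[(1S,2R,5R)-5-(benzyloxy)-2-methyl-5-(propan-2-yl)-2-(prop-2-en-1-yl)cyclopentyl]-3-methylbut-3-en-1-yl 4-(benzyloxy)benzoate
Conditions: DCC, DMAP, CH2Cl2, rt
Reagents that add atoms: none
Why: Steglich esterification through the acylpyridinium ion should acylate the only free hydroxyl with retention at C6, since the C6–O bond is not broken.

Step 8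
Reactants: 13 (1S)-1-[(1S,2R,5R)-5-(benzyloxy)-2-methyl-5-(propan-2-yl)-2-(prop-2-en-1-yl)cyclopentyl]-3-methylbut-3-en-1-yl 4-(benzyloxy)benzoate
Product: 14 (3R,3aS,4S,8aR)-3-(benzyloxy)-6,8a-dimethyl-3-(propan-2-yl)-1,2,3,3a,4,5,8,8a-octahydroazulen-4-yl 4-(benzyloxy)benzoate
Conditions: RuCl2(=CHPh)(H2IMes)(PCy3) (second-generation Grubbs catalyst, 5 mol %), CH2Cl2 (5 mM), 40 °C
Reagents that add atoms: none
Why: The ruthenium benzylidene should first exchange with the unhindered monosubstituted alkene of the C1 allyl arm; the new alkylidene then adds across the 1,1-disubstituted alkene of the C6 methallyl arm to a ruthenacyclobutane, whose cycloreversion gives the C8=C9 alkene, ethylene being lost over the cycle. The closest known reaction type is ring-closing metathesis of 1,8-dienes to trisubstituted cycloheptenes with ruthenium benzylidenes that carry an N-heterocyclic carbene. Ring B is closed as a seven-membered carbocycle by alkene–alkene exchange between C8 and C9 through a metallacyclobutane, giving an endocyclic double bond without any polar or radical attack. No stereocentre is created, and the trans ring fusion is already fixed by C1 and C5 of 13. The step needs cyclisation in preference to oligomerisation or alkene migration, which the vicinal placement of the two arms on ring A, the quaternary C1 (Thorpe–Ingold effect), high dilution and the irreversible loss of ethylene should secure; the ester and both benzyl ethers are inert to the catalyst.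

Step 9
Reactants: 14 (3R,3aS,4S,8aR)-3-(benzyloxy)-6,8a-dimethyl-3-(propan-2-yl)-1,2,3,3a,4,5,8,8a-octahydroazulen-4-yl 4-(benzyloxy)benzoate
Product: 15 4β-benzyloxy-8α,9α-epoxy-trans-daucan-6α-yl 4-(benzyloxy)benzoate
Conditions: mCPBA, NaHCO3, CH2Cl2, 0 °C
Reagents that add atoms: 3-chloroperoxybenzoic acid, OOC(=O)c1cccc(Cl)c1
Why: Prilezhaev epoxidation of the sole alkene, in which the peracid should approach the cycloheptene face opposite to the axial angular methyl on C1 and set C8 and C9 together by syn addition, the benzyl-capped C4 oxygen being unable to direct the reagent to the β-face.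

Step 10
Reactants: 15 4β-benzyloxy-8α,9α-epoxy-trans-daucan-6α-yl 4-(benzyloxy)benzoate
Product: 16 (3R,3aS,4S,6S,7S,8aR)-3-(benzyloxy)-6,7-dihydroxy-6,8a-dimethyl-3-(propan-2-yl)decahydroazulen-4-yl 4-(benzyloxy)benzoate
Conditions: HClO4 (aq, cat.), THF/H2O (3:1), 0 °C to rt
Reagents that add atoms: water, O
Why: Acid-catalysed epoxide hydrolysis, in which the protonated epoxide should open at the tertiary C8 by backside attack of water (borderline SN2, trans-diaxial), inverting C8 to the 8β-alcohol while C9 keeps its α-oxygen, the α-face C6 ester being unable to reach the β-face of C8 to participate.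

Step 11
Reactants: 16 (3R,3aS,4S,6S,7S,8aR)-3-(benzyloxy)-6,7-dihydroxy-6,8a-dimethyl-3-(propan-2-yl)decahydroazulen-4-yl 4-(benzyloxy)benzoate
Product: 17 (3R,3aS,4S,6S,7S,8aR)-3,6,7-trihydroxy-6,8a-dimethyl-3-(propan-2-yl)decahydroazulen-4-yl 4-hydroxybenzoate
Conditions: H2 (1 atm), Pd(OH)2/C, EtOAc/MeOH, rt
Reagents that add atoms: none
Why: Catalytic hydrogenolysis of the aryl benzyl ether and the tertiary alkyl benzyl ether over palladium should free the phenol and the C4 alcohol, leaving the non-benzylic ester, the alcohols and all stereocentres untouched.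

**Compound list**

1 | (S)-terpinen-4-ol, (1S)-4-methyl-1-(propan-2-yl)cyclohex-3-en-1-ol | CC(C)[C@@]1(O)CC=C(C)CC1 | starting material
2 | (4S)-4-(benzyloxy)-1-methyl-4-(propan-2-yl)cyclohex-1-ene | CC(C)[C@@]1(OCc2ccccc2)CC=C(C)CC1 | intermediate
3 | ozonide of 2, a 7,8,9-trioxabicyclo[4.2.1]nonane formed as bridgehead diastereomers (not isolated) | CC(C)[C@@]1(OCc2ccccc2)CC3OOC(C)(CC1)O3 | intermediate
4 | (3S)-3-(benzyloxy)-6-oxo-3-(propan-2-yl)heptanal | CC(C)[C@@](CCC(C)=O)(OCc1ccccc1)CC=O | intermediate
5 | (5R)-5-(benzyloxy)-2-methyl-5-(propan-2-yl)cyclopent-1-ene-1-carbaldehyde | CC(C)[C@]1(OCc2ccccc2)CCC(C)=C1C=O | intermediate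
6 | (−)-B-allyldiisopinocampheylborane (from (+)-α-pinene, commercial pentane solution) | C=CCB([C@@H]1C[C@@H]2C[C@H]([C@H]1C)C2(C)C)[C@@H]1C[C@@H]2C[C@H]([C@H]1C)C2(C)C | starting material
7 | (1S)-1-[(5R)-5-(benzyloxy)-2-methyl-5-(propan-2-yl)cyclopent-1-en-1-yl]but-3-en-1-ol | CC(C)[C@]1(OCc2ccccc2)CCC(C)=C1[C@@H](O)CC=C | intermediate
8 | potassium enolate of 9, enolate oxygen cis to C4 (not isolated) | CC(C)[C@]1(OCc2ccccc2)CC[C@](C)(CC=C)/C1=C/[O-].[K+] | intermediate
9 | (1R,2R,5R)-5-(benzyloxy)-2-methyl-5-(propan-2-yl)-2-(prop-2-en-1-yl)cyclopentane-1-carbaldehyde | CC(C)[C@]1(OCc2ccccc2)CC[C@](C)(CC=C)[C@H]1C=O | intermediate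
10 | 2-methylallylmagnesium chloride (commercial THF solution) | CC(=C)C[Mg]Cl | starting material
11 | (1S)-1-[(1S,2R,5R)-5-(benzyloxy)-2-methyl-5-(propan-2-yl)-2-(prop-2-en-1-yl)cyclopentyl]-3-methylbut-3-en-1-ol | CC(C)[C@]1(OCc2ccccc2)CC[C@](C)(CC=C)[C@H]1[C@H](CC(C)=C)O | intermediate
12 | 4-(benzyloxy)benzoic acid | OC(=O)c1ccc(OCc2ccccc2)cc1 | starting material
13 | (1S)-1-[(1S,2R,5R)-5-(benzyloxy)-2-methyl-5-(propan-2-yl)-2-(prop-2-en-1-yl)cyclopentyl]-3-methylbut-3-en-1-yl 4-(benzyloxy)benzoate | CC(C)[C@]1(OCc2ccccc2)CC[C@](C)(CC=C)[C@H]1[C@H](CC(C)=C)OC(=O)c3ccc(OCc4ccccc4)cc3 | intermediate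
14 | (3R,3aS,4S,8aR)-3-(benzyloxy)-6,8a-dimethyl-3-(propan-2-yl)-1,2,3,3a,4,5,8,8a-octahydroazulen-4-yl 4-(benzyloxy)benzoate (4β-benzyloxy-trans-dauc-8-en-6α-yl ester) | CC(C)[C@]1(OCc2ccccc2)CC[C@]3(C)CC=C(C)C[C@H](OC(=O)c4ccc(OCc5ccccc5)cc4)[C@H]31 | intermediate
15 | 4β-benzyloxy-8α,9α-epoxy-trans-daucan-6α-yl 4-(benzyloxy)benzoate | CC(C)[C@]1(OCc2ccccc2)CC[C@]3(C)C[C@@H]4O[C@]4(C)C[C@H](OC(=O)c5ccc(OCc6ccccc6)cc5)[C@H]31 | intermediate
16 | (3R,3aS,4S,6S,7S,8aR)-3-(benzyloxy)-6,7-dihydroxy-6,8a-dimethyl-3-(propan-2-yl)decahydroazulen-4-yl 4-(benzyloxy)benzoate (4β-benzyloxy-8β,9α-dihydroxy-trans-daucan-6α-yl ester) | CC(C)[C@]1(OCc2ccccc2)CC[C@]3(C)C[C@H](O)[C@@](C)(O)C[C@H](OC(=O)c4ccc(OCc5ccccc5)cc4)[C@H]31 | intermediate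
17 | (3R,3aS,4S,6S,7S,8aR)-3,6,7-trihydroxy-6,8a-dimethyl-3-(propan-2-yl)decahydroazulen-4-yl 4-hydroxybenzoate (4β,8β,9α-trihydroxy-trans-daucan-6α-yl 4-hydroxybenzoate, CNP0197754.1) | CC(C)[C@]1(O)CC[C@]2(C)C[C@H](O)[C@@](C)(O)C[C@H](OC(=O)c3ccc(O)cc3)[C@H]21 | target

**Step count and risks**

Total step count: 11. Longest linear sequence: 11 steps (from 1 to 17).

Steps most likely to fail, riskiest first:

Step 5. The allyl group may cross to the benzyloxy face through a transition state with the alkoxide in the inside position, so that the chirality transfer from C6 to C1 erodes; the potassium enolate may also expel benzyloxide by E1cB. The fallback sets out from 7 and comes back at 9. Lithium 4,4′-di-tert-butylbiphenylide in THF at −78 °C should cleave the tertiary benzyl ether without touching the alkenes and give the diol (1S)-1-[(5R)-5-hydroxy-2-methyl-5-(propan-2-yl)cyclopent-1-en-1-yl]but-3-en-1-ol F1. With excess KH in THF at rt the dipotassium bis-alkoxide rearranges; a six-membered O–K–O chelate should hold the carbinol oxygen next to the C4 oxygen, so that the allyl group of the S carbinol can lie only on the opposite face, and the C4 oxide cannot act as a leaving group. Quenching with AcOH at −78 °C gives the hydroxy aldehyde (1R,2R,5R)-5-hydroxy-2-methyl-5-(propan-2-yl)-2-(prop-2-en-1-yl)cyclopentane-1-carbaldehyde F2. Benzylation of the tertiary alcohol under neutral conditions (2-benzyloxy-1-methylpyridinium triflate, MgO, PhCF3, 85 °C), followed by a brief K2CO3/MeOH equilibration of C5, leads back to 9.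

Step 9. The peracid may attack both faces of the cycloheptene; the β-epoxide would lead after hydrolysis to the 8α,9β-diol. The fallback sets out from 11 and comes back at 15. Ring closure is carried out on the free alcohol with the same ruthenium catalyst (CH2Cl2, 5 mM, 40 °C) to give the homoallylic alcohol 4β-benzyloxy-trans-dauc-8-en-6α-ol F3. VO(acac)2 and t-BuOOH in CH2Cl2 should then deliver oxygen from the face of the C6 hydroxyl (hydroxyl-directed epoxidation of a homoallylic alcohol), giving the epoxy alcohol 4β-benzyloxy-8α,9α-epoxy-trans-daucan-6α-ol F4. Steglich esterification with 12 (DCC, DMAP, CH2Cl2) gives 15.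

Step 6. Chelation may be incomplete, so that the Grignard reagent adds to both faces of the formyl group and a C6 epimer mixture results. The fallback sets out from 11 as obtained (admixed with its C6 epimer) and comes back at 11 as the single epimer. Dess–Martin oxidation (NaHCO3, CH2Cl2, 0 °C) converts the mixture to the β,γ-unsaturated ketone 1-[(1R,2R,5R)-5-(benzyloxy)-2-methyl-5-(propan-2-yl)-2-(prop-2-en-1-yl)cyclopentyl]-3-methylbut-3-en-1-one F5. Catalyst-controlled reduction with (R)-2-methyl-CBS-oxazaborolidine and catecholborane in toluene at −78 °C should set C6 as S, by hydride delivery instead of carbon–carbon bond formation.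

**Further compounds**

F1 | step 5 | (1S)-1-[(5R)-5-hydroxy-2-methyl-5-(propan-2-yl)cyclopent-1-en-1-yl]but-3-en-1-ol | CC(C)[C@]1(O)CCC(C)=C1[C@@H](O)CC=C
F2 | step 5 | (1R,2R,5R)-5-hydroxy-2-methyl-5-(propan-2-yl)-2-(prop-2-en-1-yl)cyclopentane-1-carbaldehyde | CC(C)[C@]1(O)CC[C@](C)(CC=C)[C@H]1C=O
F3 | step 9 | (3R,3aS,4S,8aR)-3-(benzyloxy)-6,8a-dimethyl-3-(propan-2-yl)-1,2,3,3a,4,5,8,8a-octahydroazulen-4-ol (4β-benzyloxy-trans-dauc-8-en-6α-ol) | CC(C)[C@]1(OCc2ccccc2)CC[C@]3(C)CC=C(C)C[C@H](O)[C@H]31
F4 | step 9 | 4β-benzyloxy-8α,9α-epoxy-trans-daucan-6α-ol | CC(C)[C@]1(OCc2ccccc2)CC[C@]3(C)C[C@@H]4O[C@]4(C)C[C@H](O)[C@H]31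
F5 | step 6 | 1-[(1R,2R,5R)-5-(benzyloxy)-2-methyl-5-(propan-2-yl)-2-(prop-2-en-1-yl)cyclopentyl]-3-methylbut-3-en-1-one | CC(C)[C@]1(OCc2ccccc2)CC[C@](C)(CC=C)[C@H]1C(=O)CC(C)=C
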